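**Retrosynthetic overview**

1. The last bond made is the ester C–O bond: racemic tetracyclic acid + methanol under a chiral acyl-transfer catalyst. This one step installs the methyl ester and selects the absolute configuration.
2. The tetracycle comes from an acyclic dienediyne in one cascade. Ring order: cyclooctatriene (8π), then cyclobutane + cyclohexadiene (6π), then cyclopentane + second cyclohexene (intramolecular Diels–Alder).
3. The dienediyne ester comes from an allylic bromide and a dienylboronate (allyl–alkenyl Suzuki); the boronate comes from boronoacrolein by Wittig reaction.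
4. The allylic bromide comes from a dienediynol, made by Cadiot–Chodkiewicz coupling of an (E)-enyne (from undec-10-enal by alkene isomerisation and HWE) with bromo-pentenynol.

Assumption: every compound after the electrocyclisation cascade is racemic until the last step (SMILES show the enantiomer of the target series); the catalyst antipode in the last step is assigned by analogy with the α-arylpropanoic acid model and would be confirmed on a trial scale.

Core numbering used in names: cyclobutane C1–C2–C3–C12; cyclohexene C3–C4=C5–C6–C11–C12; cyclopentane C1–C13–C10–C11–C12; cyclohexene C6–C7–C8=C9–C10–C11; side chain on C2, carboxyl on C7.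

**Route**

Step 1
Reactants: 1 undec-10-enal
Product: 2 (E)-undec-9-enal
Conditions: Grotjahn-type Cp*Ru(κ2-P,N-imidazolylphosphine)(MeCN)PF6 (1 mol %), acetone, rt
Reagents that add atoms: none
Why: Catalytic alkene monoisomerisation; the pendant imidazole base shuttles one allylic proton and the catalyst stops after a single migration, giving the (E)-2-alkene (>95% E) with the remote aldehyde untouched.

Step 2
Reactants: 2 (E)-undec-9-enal; 3 diethyl [3-(trimethylsilyl)prop-2-yn-1-yl]phosphonate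
Product: 5 (3E,12E)-tetradeca-3,12-dien-1-yne, via silyl enyne 4 (not isolated)
Conditions: LiHMDS, THF, −78 → 0 °C; then K2CO3 (0.2 equiv), MeOH, rt
Reagents that add atoms: none
Why: Horner–Wadsworth–Emmons olefination with the propargyl-stabilised phosphonate anion gives the (E)-enyne (minor Z isomer removed on AgNO3–silica), and methanolic carbonate then cleaves the C–Si bond.

Step 3
Reactants: 6 (E)-pent-2-en-4-yn-1-ol
Product: 7 (E)-5-bromopent-2-en-4-yn-1-ol
Conditions: NBS, AgNO3 (10 mol %), acetone, rt, dark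
Reagents that add atoms: N-bromosuccinimide, O=C1CCC(=O)N1Br
Why: Silver acetylide formation followed by electrophilic bromination converts the terminal alkyne into the 1-bromoalkyne without touching the allylic alcohol or the alkene.

Step 4
Reactants: 5 (3E,12E)-tetradeca-3,12-dien-1-yne; 7 (E)-5-bromopent-2-en-4-yn-1-ol
Product: 8 (2E,8E,17E)-nonadeca-2,8,17-triene-4,6-diyn-1-ol
Conditions: CuCl (10 mol %), NH2OH·HCl, n-BuNH2 (30% aq), Et2O, 0 °C
Reagents that add atoms: none
Why: Cadiot–Chodkiewicz coupling; the copper acetylide of 5 couples with the bromoalkyne (hydroxylamine keeps Cu(I) and suppresses homocoupling) to give the unsymmetrical 1,3-diyne with all three E-alkenes intact.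

Step 5
Reactants: 8 (2E,8E,17E)-nonadeca-2,8,17-triene-4,6-diyn-1-ol
Product: 9 (2E,8E,17E)-1-bromononadeca-2,8,17-triene-4,6-diyne
Conditions: CBr4, PPh3, CH2Cl2, −20 → 0 °C (used at once)
Reagents that add atoms: carbon tetrabromide, BrC(Br)(Br)Br
Why: Appel reaction; the alkoxyphosphonium of the primary allylic alcohol is displaced by bromide (SN2) at low temperature without allylic transposition.

Step 6
Reactants: 10 (E)-3-(4,4,5,5-tetramethyl-1,3,2-dioxaborolan-2-yl)prop-2-enal; 11 tert-butyl (triphenyl-λ5-phosphanylidene)acetate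
Product: 12 tert-butyl (2E,4E)-5-(4,4,5,5-tetramethyl-1,3,2-dioxaborolan-2-yl)penta-2,4-dienoate
Conditions: CH2Cl2, rt
Reagents that add atoms: none
Why: Wittig reaction of the stabilised ylide with the enal gives the new C2=C3 bond E and leaves the C–B bond and the E-boryl alkene untouched.

Step 7
Reactants: 9 (2E,8E,17E)-1-bromononadeca-2,8,17-triene-4,6-diyne; 12 tert-butyl (2E,4E)-5-(4,4,5,5-tetramethyl-1,3,2-dioxaborolan-2-yl)penta-2,4-dienoate
Product: 13 tert-butyl (2E,4E,7E,13E,22E)-tetracosa-2,4,7,13,22-pentaene-9,11-diynoate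
Conditions: Pd(PPh3)4 (5 mol %), CsF (3 equiv), THF, 50 °C
Reagents that add atoms: none
Why: Suzuki–Miyaura allyl–alkenyl coupling; the π-allyl-palladium from the allylic bromide couples at its CH2 terminus (which keeps the E-enediyne conjugated) with retention of the dienyl geometry, giving the skipped 1,4-diene.

Step 8
Reactants: 13 tert-butyl (2E,4E,7E,13E,22E)-tetracosa-2,4,7,13,22-pentaene-9,11-diynoate
Product: 17 tert-butyl rac-(1S,2S,3R,6R,7R,10S,11S,12S)-2-[(8E)-dec-8-en-1-yl]tetracyclo[8.2.1.0^{3,12}.0^{6,11}]trideca-4,8-diene-7-carboxylate, via tetraene 14 (not isolated), via cyclooctatriene 15 (not isolated), via bicyclo[4.2.0]octadiene 16 (not isolated)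
Conditions: H2 (1 atm), Lindlar catalyst, quinoline, CH2Cl2, 25 °C; filter; PhMe, 110 °C
Reagents that add atoms: none
Why: Lindlar syn-semihydrogenation gives the (E,Z,Z,E)-tetraene, which closes at 25 °C by conrotatory 8π (C1/C2 trans) and disrotatory 6π (C3/C12 cis) electrocyclisation; at 110 °C the reversible 6π step funnels material through the isomer with the dienyl arm endo, whose suprafacial intramolecular Diels–Alder reaction through the only tether-allowed transition state sets C6, C7, C10 and C11 relative to C1/C2, and the product is racemic because both helical senses of the 8π closure are equally likely.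

Step 9
Reactants: 17 tert-butyl rac-(1S,2S,3R,6R,7R,10S,11S,12S)-2-[(8E)-dec-8-en-1-yl]tetracyclo[8.2.1.0^{3,12}.0^{6,11}]trideca-4,8-diene-7-carboxylate
Product: 18 rac-(1S,2S,3R,6R,7R,10S,11S,12S)-2-[(8E)-dec-8-en-1-yl]tetracyclo[8.2.1.0^{3,12}.0^{6,11}]trideca-4,8-diene-7-carboxylic acid
Conditions: TFA, CH2Cl2, 0 °C → rt
Reagents that add atoms: none
Why: Acidolysis of the tert-butyl ester (E1 loss of isobutylene) frees the acid without base, so the C7 stereocentre α to the carbonyl and the β,γ-alkene are not disturbed.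

Step 10
Reactants: 18 rac-(1S,2S,3R,6R,7R,10S,11S,12S)-2-[(8E)-dec-8-en-1-yl]tetracyclo[8.2.1.0^{3,12}.0^{6,11}]trideca-4,8-diene-7-carboxylic acid
Product: 19 methyl (1S,2S,3R,6R,7R,10S,11S,12S)-2-[(8E)-dec-8-en-1-yl]tetracyclo[8.2.1.0^{3,12}.0^{6,11}]trideca-4,8-diene-7-carboxylate
Conditions: (S)-benzotetramisole (5 mol %), Piv2O (0.6 equiv), MeOH (0.45 equiv), i-Pr2NEt (1.2 equiv), CH2Cl2, −20 → 0 °C, stop near 45% conversion; NaHCO3 wash
Reagents that add atoms: methanol, CO
Why: Proposed new method: enantiomer-selective acyl transfer to methanol, in which the mixed pivalic anhydride of 18 acylates the chiral isothiourea and only the (7R)-acid can give an acyl-isothiouronium with the syn O···S geometry, the C8=C9 π bond stacked on the cationic ring and the small α-H facing the incoming nucleophile, so this ion pair alone is methanolysed (pivalate as general base) while the enantiomeric acid stays unreacted and is washed out, which forms the ester C–O bond and fixes the absolute configuration of all eight stereocentres in one operation; the closest known reaction type is the isothiourea/pivalic anhydride kinetic resolution of racemic α-arylalkanoic acids by asymmetric esterification with bulky diarylmethanols, not shown for a β,γ-alkenyl polycyclic acid or for methanol as the nucleophile.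

**Compound list**

1 | undec-10-enal | C=CCCCCCCCCC=O | starting material
2 | (E)-undec-9-enal | C/C=C/CCCCCCCC=O | intermediate
3 | diethyl [3-(trimethylsilyl)prop-2-yn-1-yl]phosphonate | CCOP(=O)(CC#C[Si](C)(C)C)OCC | starting material
4 | trimethyl[(3E,12E)-tetradeca-3,12-dien-1-yn-1-yl]silane | C/C=C/CCCCCCC/C=C/C#C[Si](C)(C)C | intermediate
5 | (3E,12E)-tetradeca-3,12-dien-1-yne | C/C=C/CCCCCCC/C=C/C#C | intermediate
6 | (E)-pent-2-en-4-yn-1-ol | OC/C=C/C#C | starting material
7 | (E)-5-bromopent-2-en-4-yn-1-ol | OC/C=C/C#CBr | intermediate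
8 | (2E,8E,17E)-nonadeca-2,8,17-triene-4,6-diyn-1-ol | OC/C=C/C#CC#C/C=C/CCCCCCC/C=C/C | intermediate
9 | (2E,8E,17E)-1-bromononadeca-2,8,17-triene-4,6-diyne | BrC/C=C/C#CC#C/C=C/CCCCCCC/C=C/C | intermediate
10 | (E)-3-(4,4,5,5-tetramethyl-1,3,2-dioxaborolan-2-yl)prop-2-enal | O=C/C=C/B1OC(C)(C)C(C)(C)O1 | starting material
11 | tert-butyl (triphenyl-λ5-phosphanylidene)acetate | CC(C)(C)OC(=O)C=P(c1ccccc1)(c1ccccc1)c1ccccc1 | starting material
12 | tert-butyl (2E,4E)-5-(4,4,5,5-tetramethyl-1,3,2-dioxaborolan-2-yl)penta-2,4-dienoate | CC(C)(C)OC(=O)/C=C/C=C/B1OC(C)(C)C(C)(C)O1 | intermediate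
13 | tert-butyl (2E,4E,7E,13E,22E)-tetracosa-2,4,7,13,22-pentaene-9,11-diynoate | CC(C)(C)OC(=O)/C=C/C=C/C/C=C/C#CC#C/C=C/CCCCCCC/C=C/C | intermediate
14 | tert-butyl (2E,4E,7E,9Z,11Z,13E,22E)-tetracosa-2,4,7,9,11,13,22-heptaenoate | CC(C)(C)OC(=O)/C=C/C=C/C/C=C/C=C\C=C/C=C/CCCCCCC/C=C/C | intermediate
15 | tert-butyl (2E,4E)-6-[rac-(1R,8R)-8-[(8E)-dec-8-en-1-yl]cycloocta-2,4,6-trien-1-yl]hexa-2,4-dienoate (trans, racemate) | C/C=C/CCCCCCC[C@@H]1/C=C\C=C/C=C\[C@H]1C/C=C/C=C/C(=O)OC(C)(C)C | intermediate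
16 | tert-butyl (2E,4E)-6-[rac-(1R,6S,7S,8S)-8-[(8E)-dec-8-en-1-yl]bicyclo[4.2.0]octa-2,4-dien-7-yl]hexa-2,4-dienoate (cis-fused, 7,8-trans, dienyl arm endo, racemate) | C/C=C/CCCCCCC[C@@H]1[C@H]2C=CC=C[C@H]2[C@H]1C/C=C/C=C/C(=O)OC(C)(C)C | intermediate
17 | tert-butyl rac-(1S,2S,3R,6R,7R,10S,11S,12S)-2-[(8E)-dec-8-en-1-yl]tetracyclo[8.2.1.0^{3,12}.0^{6,11}]trideca-4,8-diene-7-carboxylate (racemate) | C/C=C/CCCCCCC[C@@H]1[C@H]2C=C[C@@H]3[C@@H]4[C@H]2[C@H]1C[C@H]4C=C[C@H]3C(=O)OC(C)(C)C | intermediate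
18 | rac-(1S,2S,3R,6R,7R,10S,11S,12S)-2-[(8E)-dec-8-en-1-yl]tetracyclo[8.2.1.0^{3,12}.0^{6,11}]trideca-4,8-diene-7-carboxylic acid (racemate) | C/C=C/CCCCCCC[C@@H]1[C@H]2C=C[C@@H]3[C@@H]4[C@H]2[C@H]1C[C@H]4C=C[C@H]3C(=O)O | intermediate
19 | methyl (1S,2S,3R,6R,7R,10S,11S,12S)-2-[(8E)-dec-8-en-1-yl]tetracyclo[8.2.1.0^{3,12}.0^{6,11}]trideca-4,8-diene-7-carboxylate | C/C=C/CCCCCCC[C@@H]1[C@H]2C=C[C@@H]3[C@@H]4[C@H]2[C@H]1C[C@H]4C=C[C@H]3C(=O)OC | target

**Step count and risks**

Total steps: 10. Longest linear sequence: 8 (steps 1, 2, 4, 5, 7, 8, 9, 10).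

Most likely to fail, step 10 (proposed method). The selectivity factor with methanol as the nucleophile may be too low to deliver a single enantiomer, and the maximum yield is about 45%. The fallback uses known chemistry, sets out from 18 and comes back at 19. Racemic 18 is N-acylated onto (S)-4-benzyloxazolidin-2-one (PivCl, Et3N, LiCl, THF). The two diastereomeric imides are separated on silica: (4S)-4-benzyl-3-[(1S,2S,3R,6R,7R,10S,11S,12S)-2-[(8E)-dec-8-en-1-yl]tetracyclo[8.2.1.0^{3,12}.0^{6,11}]trideca-4,8-diene-7-carbonyl]oxazolidin-2-one F1 and its diastereomer from the enantiomeric acid, (4S)-4-benzyl-3-[(1R,2R,3S,6S,7S,10R,11R,12R)-2-[(8E)-dec-8-en-1-yl]tetracyclo[8.2.1.0^{3,12}.0^{6,11}]trideca-4,8-diene-7-carbonyl]oxazolidin-2-one F2. F1 is then cleaved with MeOMgBr in MeOH/THF at 0 °C, which gives 19 directly and returns the auxiliary.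

Second, step 7. The π-allyl intermediate sits next to an enediyne, so allenic (1,5-) or branched coupling products and decomposition of bromide 9 are possible. The fallback makes the allyl–alkenyl bond on a substrate that has no alkyne; it sets out from 12 (with 5 as the alkyne partner) and comes back at 13. Commercial (E)-1,3-dichloropropene is coupled at its allylic chloride only with 12 (Pd(PPh3)4, CsF, THF) to give tert-butyl (2E,4E,7E)-8-chloroocta-2,4,7-trienoate F3. Sonogashira coupling of the vinyl chloride with ethynyltrimethylsilane (PdCl2(PhCN)2, CuI, piperidine) gives tert-butyl (2E,4E,7E)-10-(trimethylsilyl)deca-2,4,7-trien-9-ynoate F4, and TBAF/AcOH removes silicon to give tert-butyl (2E,4E,7E)-deca-2,4,7-trien-9-ynoate F5. Enyne 5 is brominated (NBS, AgNO3) to (3E,12E)-1-bromotetradeca-3,12-dien-1-yne F6, and Cadiot–Chodkiewicz coupling of F5 with F6 gives 13.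

Third, step 8. The semihydrogenation must spare five other C=C bonds, and the thermal cascade runs on the most advanced material. The fallback reduces one stage earlier; it sets out from 8 and comes back at 16. Lindlar semihydrogenation of dienediynol 8 gives (2E,4Z,6Z,8E,17E)-nonadeca-2,4,6,8,17-pentaen-1-ol F7, which closes at room temperature through rac-[(1R,8R)-8-[(8E)-dec-8-en-1-yl]cycloocta-2,4,6-trien-1-yl]methanol F8 to rac-[(1R,6R,7S,8R)-8-[(8E)-dec-8-en-1-yl]bicyclo[4.2.0]octa-2,4-dien-7-yl]methanol F9. Appel bromination gives rac-(1R,6R,7S,8R)-7-(bromomethyl)-8-[(8E)-dec-8-en-1-yl]bicyclo[4.2.0]octa-2,4-diene F10. Alkyl–alkenyl Suzuki coupling of this unactivated primary bromide with 12 (Pd(OAc)2, P(t-Bu)2Me, KOt-Bu, t-AmOH, rt) gives 16, which is heated at 110 °C as in step 8.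

Further compounds
F1 | step 10 | (4S)-4-benzyl-3-[(1S,2S,3R,6R,7R,10S,11S,12S)-2-[(8E)-dec-8-en-1-yl]tetracyclo[8.2.1.0^{3,12}.0^{6,11}]trideca-4,8-diene-7-carbonyl]oxazolidin-2-one | C/C=C/CCCCCCC[C@@H]1[C@H]2C=C[C@@H]3[C@@H]4[C@H]2[C@H]1C[C@H]4C=C[C@H]3C(=O)N1[C@@H](Cc2ccccc2)COC1=O
F2 | step 10 | (4S)-4-benzyl-3-[(1R,2R,3S,6S,7S,10R,11R,12R)-2-[(8E)-dec-8-en-1-yl]tetracyclo[8.2.1.0^{3,12}.0^{6,11}]trideca-4,8-diene-7-carbonyl]oxazolidin-2-one | C/C=C/CCCCCCC[C@H]1[C@@H]2C=C[C@H]3[C@H]4[C@@H]2[C@@H]1C[C@@H]4C=C[C@@H]3C(=O)N1[C@@H](Cc2ccccc2)COC1=O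
F3 | step 7 | tert-butyl (2E,4E,7E)-8-chloroocta-2,4,7-trienoate | CC(C)(C)OC(=O)/C=C/C=C/C/C=C/Cl
F4 | step 7 | tert-butyl (2E,4E,7E)-10-(trimethylsilyl)deca-2,4,7-trien-9-ynoate | CC(C)(C)OC(=O)/C=C/C=C/C/C=C/C#C[Si](C)(C)C
F5 | step 7 | tert-butyl (2E,4E,7E)-deca-2,4,7-trien-9-ynoate | CC(C)(C)OC(=O)/C=C/C=C/C/C=C/C#C
F6 | step 7 | (3E,12E)-1-bromotetradeca-3,12-dien-1-yne | C/C=C/CCCCCCC/C=C/C#CBr
F7 | step 8 | (2E,4Z,6Z,8E,17E)-nonadeca-2,4,6,8,17-pentaen-1-ol | OC/C=C/C=C\C=C/C=C/CCCCCCC/C=C/C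
F8 | step 8 | rac-[(1R,8R)-8-[(8E)-dec-8-en-1-yl]cycloocta-2,4,6-trien-1-yl]methanol | C/C=C/CCCCCCC[C@@H]1/C=C\C=C/C=C\[C@H]1CO
F9 | step 8 | rac-[(1R,6R,7S,8R)-8-[(8E)-dec-8-en-1-yl]bicyclo[4.2.0]octa-2,4-dien-7-yl]methanol | C/C=C/CCCCCCC[C@@H]1[C@H]2C=CC=C[C@H]2[C@H]1CO
F10 | step 8 | rac-(1R,6R,7S,8R)-7-(bromomethyl)-8-[(8E)-dec-8-en-1-yl]bicyclo[4.2.0]octa-2,4-diene | C/C=C/CCCCCCC[C@@H]1[C@H]2C=CC=C[C@H]2[C@H]1CBr
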